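Locants: pyranone O1, C2(=O), C3=C4, C5, C6. Side chain: C1′ (CHOH), oxolane carbons C2′–C5′, C6′ (acyloxy carbon), C7′ (methyl). TBS = tert-butyldimethylsilyl.
Enabling feature: the oxolane ring carries its exocyclic carbons C1′ (on C2′) and C6′ (on C5′) cis, C1′ is bonded to C6, and C6′ bears an oxygen. Re-tying C6′ to C6 (retro-Baeyer–Villiger) lays a three-carbon bridge C6′–C6–C1′ over the ring, which gives an 8-oxabicyclo[3.2.1]octan-3-one.
Cuts, in retrosynthetic order: silyl ethers; C3=C4 (metathesis) and O1–C2 (acrylate); C5–C6 (allylation); coumarate ester C–O; C6′–O back to C6′–C6; C7′–C6′ (enolate methylation). Last, C5′–C6′ and C1′–C2′ go together in a retro-(4+3) to furan and a C3 oxyallyl cation.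
Forward order: the oxolane comes first, as dearomatised furan inside a temporary seven-membered carbocycle. The carbocycle is then expanded to a temporary seven-membered lactone, C1′ is oxygenated, the lactone is opened, the coumarate is attached, the chain is grown at C6, and the pyranone ring is closed last.
Stereochemistry: C2′/C5′ are cis from the suprafacial (4+3) addition. The absolute sense and C6′ come from chiral lithium amide desymmetrisation, exo methylation and retentive migration. C1′ comes from exo hydride delivery to the bicyclic keto lactone, and C6 from matched, reagent-controlled allylboration.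

Key step: step 1

Assumption: the (S,S)-amide is taken to remove the exo α-proton on the side that becomes C6′, by analogy with conformationally locked cyclohexanones. If the sense is the reverse, the (R,R)-amide is used and nothing else changes.

Step 1
Reactants: 1 furan; 2 1,1,3-trichloroacetone
Product: 4 2,4-dichloro-8-oxabicyclo[3.2.1]oct-6-en-3-one as a mixture of C–Cl epimers, via 1,3-dichloro-2-oxidoallyl cation 3 (not isolated)
Conditions: Et3N, CF3CH2OH, furan in excess, 0 °C to rt
Reagents that add atoms: none
Why: Triethylamine enolises 2 toward the CH2Cl group, and the ionising, weakly nucleophilic fluoro alcohol assists loss of chloride from the CHCl2 terminus to give the chlorine-stabilised 2-oxidoallyl cation 3, a 2π three-carbon partner. This cation adds across C2 and C5 of furan (the 4π partner) in a (4+3) cycloaddition, the well-known reaction type of polyhaloketone-derived oxyallyl cations with furans, and so forms the C5′–C6′ and C1′–C2′ bonds in one event while the aromatic ring is dearomatised to the 2,5-dihydrofuran that becomes the oxolane. One ring is closed, the seven-membered carbocycle, by cycloaddition of both allyl termini to the two furan α-carbons, and the former furan ring becomes its oxygen bridge. The bridgehead stereocentres C2′ and C5′ are set cis because both bonds form on one face of the planar furan and a three-carbon bridge cannot span opposite faces; the two C–Cl centres follow from the W-shaped cation and the compact or extended approach, and they do not matter because step 2 erases them. The step needs periselectivity for (4+3) closure over electrophilic substitution at a furan α-carbon and over solvent capture of 3; this is secured by the two chlorine substituents that stabilise the cation, the two equivalent open α-positions of furan, and the excess of furan in a poorly nucleophilic medium.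

Step 2
Reactants: 4 2,4-dichloro-8-oxabicyclo[3.2.1]oct-6-en-3-one
Product: 5 meso-8-oxabicyclo[3.2.1]octan-3-one
Conditions: H2 (1 atm), Pd/C, NaOAc, EtOH, rt
Reagents that add atoms: none
Why: Heterogeneous catalytic hydrogenation saturates the C3′=C4′ alkene and, by hydrodehalogenation of the two carbonyl-activated C–Cl bonds with acetate as acid scavenger, funnels all chloride epimers of 4 into the one meso ketone 5, whose only stereocentres are the cis bridgeheads from step 1.

Step 3
Reactants: 5 meso-8-oxabicyclo[3.2.1]octan-3-one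
Product: 7 (1S,2S,5R)-2-methyl-8-oxabicyclo[3.2.1]octan-3-one (methyl exo and axial), via lithium enolate 6 (not isolated)
Conditions: (S,S)-bis(1-phenylethyl)amine·HCl, n-BuLi (2 equiv), THF, −78 °C to rt, then −100 °C; add 5; then MeI, DMPU, −78 to −45 °C
Reagents that add atoms: iodomethane, CI
Why: This is a desymmetrising enantioselective deprotonation followed by enolate alkylation, in which the C2-symmetric chiral lithium amide–LiCl aggregate removes one of the two enantiotopic exo (axial) α-protons and so fixes the absolute sense of C5′ and C2′, and the locked enolate 6 takes methyl iodide on its exo face, anti to the ethano bridge, so that C6′ forms with an axial methyl group.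

Step 4
Reactants: 7 (1S,2S,5R)-2-methyl-8-oxabicyclo[3.2.1]octan-3-one
Product: 8 (1S,2S,6R)-2-methyl-3,9-dioxabicyclo[4.2.1]nonan-4-one
Conditions: mCPBA, CH2Cl2, 0 °C to rt
Reagents that add atoms: 3-chloroperoxybenzoic acid, OOC(=O)c1cccc(Cl)c1
Why: In this Baeyer–Villiger oxidation the secondary carbon C6′ migrates in preference to the C1′ methylene and with retention, which converts the helper bond C6′–C6 into the C6′–O bond and delivers the (S,S) threo relation between C6′ and C5′ inside a temporary seven-membered lactone.

Step 5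
Reactants: 8 (1S,2S,6R)-2-methyl-3,9-dioxabicyclo[4.2.1]nonan-4-one
Product: 9 (1S,2S,6R,E)-5-[(dimethylamino)methylidene]-2-methyl-3,9-dioxabicyclo[4.2.1]nonan-4-one
Conditions: t-BuOCH(NMe2)2, toluene, 90 °C
Reagents that add atoms: tert-butoxybis(dimethylamino)methane (Bredereck's reagent), CC(C)(C)OC(N(C)C)N(C)C
Why: Aminomethylenation of the single α-methylene group (C1′) of the lactone with Bredereck's reagent gives the enamino lactone under thermal conditions, avoids a stoichiometric metal enolate that could expel the β-oxygen bridge, and touches no stereocentre.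

Step 6
Reactants: 9 enamino lactone
Product: 10 (1S,2S,6R)-2-methyl-3,9-dioxabicyclo[4.2.1]nonane-4,5-dione
Conditions: O3, CH2Cl2, −78 °C; then Me2S
Reagents that add atoms: ozone, [O-][O+]=O
Why: Ozonolysis cleaves the electron-rich enamine C=C bond and leaves the C1′ ketone, while C2′, although now α to a ketone, cannot epimerise because the bicyclic frame allows only the cis bridge.

Step 7
Reactants: 10 (1S,2S,6R)-2-methyl-3,9-dioxabicyclo[4.2.1]nonane-4,5-dione
Product: 11 (1S,2S,5S,6R)-5-hydroxy-2-methyl-3,9-dioxabicyclo[4.2.1]nonan-4-one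
Conditions: LiBH(s-Bu)3, THF, −78 °C; AcOH quench
Reagents that add atoms: none
Why: In this substrate-controlled ketone reduction the bulky trialkylborohydride should attack the far more electrophilic C1′ ketone rather than the lactone, from the exo face beside the one-atom oxygen bridge and away from the C3′–C4′ ethano bridge, so that the new hydroxyl points endo and C1′ forms as (S), threo to C2′.

Step 8
Reactants: 11 (1S,2S,5S,6R)-5-hydroxy-2-methyl-3,9-dioxabicyclo[4.2.1]nonan-4-one
Product: 12 (1S,2S,5S,6R)-5-[(tert-butyldimethylsilyl)oxy]-2-methyl-3,9-dioxabicyclo[4.2.1]nonan-4-one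
Conditions: TBSOTf, 2,6-lutidine, CH2Cl2, 0 °C
Reagents that add atoms: tert-butyldimethylsilyl triflate, CC(C)(C)[Si](C)(C)OS(=O)(=O)C(F)(F)F
Why: Silyl ether formation with the reactive triflate protects the hindered α-hydroxy lactone without a base strong enough to enolise it, so C1′ is kept.

Step 9
Reactants: 12 silyloxy lactone
Product: 13 (2S)-2-[(tert-butyldimethylsilyl)oxy]-2-{(2R,5S)-5-[(1S)-1-hydroxyethyl]oxolan-2-yl}-N-methoxy-N-methylacetamide
Conditions: MeNH(OMe)·HCl, AlMe3, CH2Cl2, 0 °C to rt; aqueous work-up
Reagents that add atoms: N,O-dimethylhydroxylamine hydrochloride, CNOC.Cl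
Why: Weinreb aminolysis of the lactone with the aluminium amide made in situ opens the temporary seven-membered ring, stores C6 as an aldehyde equivalent and frees only the C6′ hydroxyl, which differentiates the three oxygenated carbons without extra protecting groups.

Step 10
Reactants: 14 (E)-4-hydroxycinnamic acid (p-coumaric acid)
Product: 16 (E)-3-{4-[(tert-butyldimethylsilyl)oxy]phenyl}prop-2-enoic acid, via bis-silylated coumarate 15 (not isolated)
Conditions: TBSCl (2.2 equiv), imidazole, DMF, rt; then AcOH–THF–H2O, rt
Reagents that add atoms: tert-butyldimethylsilyl chloride, CC(C)(C)[Si](C)(C)Cl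
Why: Exhaustive silylation followed by selective hydrolysis of the labile silyl ester leaves the phenol masked and the acid free for coupling, with the E alkene untouched.

Step 11
Reactants: 13 hydroxy Weinreb amide; 16 TBS-protected p-coumaric acid
Product: 17 (1S)-1-{(2S,5R)-5-[(1S)-1-[(tert-butyldimethylsilyl)oxy]-2-[methoxy(methyl)amino]-2-oxoethyl]oxolan-2-yl}ethyl (E)-3-{4-[(tert-butyldimethylsilyl)oxy]phenyl}prop-2-enoate
Conditions: DCC, DMAP (cat.), CH2Cl2, 0 °C to rt
Reagents that add atoms: none
Why: Steglich esterification acylates the C6′ oxygen, so the C6′–O bond is not broken and the (S) configuration is retained.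

Step 12
Reactants: 17 coumarate Weinreb amide
Product: 18 (1S)-1-{(2S,5R)-5-[(1S)-1-[(tert-butyldimethylsilyl)oxy]-2-oxoethyl]oxolan-2-yl}ethyl (E)-3-{4-[(tert-butyldimethylsilyl)oxy]phenyl}prop-2-enoate
Conditions: Cp2Zr(H)Cl, THF, rt; aqueous work-up
Reagents that add atoms: none
Why: In this chemoselective amide-to-aldehyde reduction with the Schwartz reagent, hydride transfer to the Weinreb amide gives a zirconated hemiaminal that collapses only on work-up, while the conjugated ester, its disubstituted alkene and the silyl ethers react far more slowly and C1′ is not exposed to base.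

Step 13
Reactants: 18 α-silyloxy aldehyde
Product: 19 (1S)-1-{(2S,5R)-5-[(1R,2R)-1-[(tert-butyldimethylsilyl)oxy]-2-hydroxypent-4-en-1-yl]oxolan-2-yl}ethyl (E)-3-{4-[(tert-butyldimethylsilyl)oxy]phenyl}prop-2-enoate (the 1R descriptor at C1′ reflects a change of CIP ranking, not of geometry)
Conditions: B-allylbis(isopinocampheyl)borane from (−)-α-pinene, Et2O, −78 °C; then H2O2, pH 7 buffer, MeOH, 0 °C
Reagents that add atoms: B-allylbis(isopinocampheyl)borane derived from (−)-α-pinene, C=CCB([C@H]1C[C@H]2C[C@@H]([C@@H]1C)C2(C)C)[C@H]1C[C@H]2C[C@@H]([C@@H]1C)C2(C)C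
Why: Brown allylboration proceeds through a closed chair transition state in which the isopinocampheyl ligands direct the allyl group to the aldehyde face that gives (R)-C6, a sense that the polar Felkin–Anh preference of the α-silyloxy aldehyde for the 1,2-anti product should reinforce.

Step 14
Reactants: 19 homoallylic alcohol
Product: 20 (1S)-1-{(2S,5R)-5-[(1S,2R)-2-(acryloyloxy)-1-[(tert-butyldimethylsilyl)oxy]pent-4-en-1-yl]oxolan-2-yl}ethyl (E)-3-{4-[(tert-butyldimethylsilyl)oxy]phenyl}prop-2-enoate
Conditions: acryloyl chloride, i-Pr2NEt, DMAP (cat.), CH2Cl2, 0 °C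
Reagents that add atoms: acryloyl chloride, C=CC(=O)Cl
Why: O-Acylation of the only free hydroxyl group installs C2 and C3 together with the second alkene needed for ring closure and touches no stereocentre.

Step 15
Reactants: 20 acrylate diene
Product: 21 (1S)-1-{(2S,5R)-5-[(S)-[(tert-butyldimethylsilyl)oxy][(2R)-6-oxo-3,6-dihydro-2H-pyran-2-yl]methyl]oxolan-2-yl}ethyl (E)-3-{4-[(tert-butyldimethylsilyl)oxy]phenyl}prop-2-enoate
Conditions: second-generation Grubbs catalyst, (H2IMes)(PCy3)Cl2Ru=CHPh (5 mol %), CH2Cl2, reflux, high dilution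
Reagents that add atoms: none
Why: Ring-closing metathesis of the two terminal alkenes closes the six-membered 5,6-dihydropyran-2-one with its necessarily Z C3=C4 bond and loses ethene, while the electron-poor, disubstituted cinnamate alkene is a much poorer metathesis partner.

Step 16
Reactants: 21 bis-silyl ether
Product: 22 target, (1S)-1-{(2S,5R)-5-[(S)-hydroxy[(2R)-6-oxo-3,6-dihydro-2H-pyran-2-yl]methyl]oxolan-2-yl}ethyl (E)-3-(4-hydroxyphenyl)prop-2-enoate
Conditions: HF·pyridine, pyridine, THF, 0 °C to rt
Reagents that add atoms: none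
Why: Fluoride-mediated desilylation under buffered acidic conditions removes the phenolic and the secondary silyl ether together and spares both esters, both enoate systems and all five stereocentres.

Compound list
1 | furan | c1ccoc1 | starting material
2 | 1,1,3-trichloroacetone | ClCC(=O)C(Cl)Cl | starting material
3 | 1,3-dichloro-2-oxidoallyl cation | [O-]C(=CCl)[CH+]Cl | intermediate
4 | 2,4-dichloro-8-oxabicyclo[3.2.1]oct-6-en-3-one (cis bridgeheads, C–Cl epimers) | O=C1C(Cl)[C@@H]2C=C[C@H](C1Cl)O2 | intermediate
5 | meso-8-oxabicyclo[3.2.1]octan-3-one | O=C1C[C@@H]2CC[C@H](C1)O2 | intermediate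
6 | lithium (1S,5R)-8-oxabicyclo[3.2.1]oct-2-en-3-olate | [Li+].[O-]C1=C[C@@H]2CC[C@H](C1)O2 | intermediate
7 | (1S,2S,5R)-2-methyl-8-oxabicyclo[3.2.1]octan-3-one (exo methyl) | C[C@H]1[C@@H]2CC[C@H](CC1=O)O2 | intermediate
8 | (1S,2S,6R)-2-methyl-3,9-dioxabicyclo[4.2.1]nonan-4-one | C[C@H]1[C@@H]2CC[C@H](CC(=O)O1)O2 | intermediate
9 | (1S,2S,6R,E)-5-[(dimethylamino)methylidene]-2-methyl-3,9-dioxabicyclo[4.2.1]nonan-4-one | C[C@H]1[C@@H]2CC[C@H](/C(=C\N(C)C)C(=O)O1)O2 | intermediate
10 | (1S,2S,6R)-2-methyl-3,9-dioxabicyclo[4.2.1]nonane-4,5-dione | C[C@H]1[C@@H]2CC[C@H](C(=O)C(=O)O1)O2 | intermediate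
11 | (1S,2S,5S,6R)-5-hydroxy-2-methyl-3,9-dioxabicyclo[4.2.1]nonan-4-one | C[C@H]1[C@@H]2CC[C@H]([C@H](O)C(=O)O1)O2 | intermediate
12 | (1S,2S,5S,6R)-5-(TBS-oxy)-2-methyl-3,9-dioxabicyclo[4.2.1]nonan-4-one | C[C@H]1[C@@H]2CC[C@H]([C@H](O[Si](C)(C)C(C)(C)C)C(=O)O1)O2 | intermediate
13 | hydroxy Weinreb amide (name in step 9) | C[C@H](O)[C@@H]1CC[C@H]([C@H](O[Si](C)(C)C(C)(C)C)C(=O)N(C)OC)O1 | intermediate
14 | (E)-4-hydroxycinnamic acid | OC(=O)/C=C/c1ccc(O)cc1 | starting material
15 | tert-butyldimethylsilyl (E)-3-{4-[(tert-butyldimethylsilyl)oxy]phenyl}prop-2-enoate | CC(C)(C)[Si](C)(C)OC(=O)/C=C/c1ccc(O[Si](C)(C)C(C)(C)C)cc1 | intermediate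
16 | (E)-3-{4-[(tert-butyldimethylsilyl)oxy]phenyl}prop-2-enoic acid | OC(=O)/C=C/c1ccc(O[Si](C)(C)C(C)(C)C)cc1 | intermediate
17 | coumarate Weinreb amide (name in step 11) | C[C@H](OC(=O)/C=C/c1ccc(O[Si](C)(C)C(C)(C)C)cc1)[C@@H]1CC[C@H]([C@H](O[Si](C)(C)C(C)(C)C)C(=O)N(C)OC)O1 | intermediate
18 | α-silyloxy aldehyde (name in step 12) | C[C@H](OC(=O)/C=C/c1ccc(O[Si](C)(C)C(C)(C)C)cc1)[C@@H]1CC[C@H]([C@H](O[Si](C)(C)C(C)(C)C)C=O)O1 | intermediate
19 | homoallylic alcohol (name in step 13) | C[C@H](OC(=O)/C=C/c1ccc(O[Si](C)(C)C(C)(C)C)cc1)[C@@H]1CC[C@H]([C@H](O[Si](C)(C)C(C)(C)C)[C@H](O)CC=C)O1 | intermediate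
20 | acrylate diene (name in step 14) | C[C@H](OC(=O)/C=C/c1ccc(O[Si](C)(C)C(C)(C)C)cc1)[C@@H]1CC[C@H]([C@H](O[Si](C)(C)C(C)(C)C)[C@H](OC(=O)C=C)CC=C)O1 | intermediate
21 | bis-TBS dihydropyranone (name in step 15) | C[C@H](OC(=O)/C=C/c1ccc(O[Si](C)(C)C(C)(C)C)cc1)[C@@H]1CC[C@H]([C@H](O[Si](C)(C)C(C)(C)C)[C@H]2CC=CC(=O)O2)O1 | intermediate
22 | target (name in step 16) | C[C@H](OC(=O)/C=C/c1ccc(O)cc1)[C@@H]1CC[C@H]([C@H](O)[C@H]2CC=CC(=O)O2)O1 | target

Total step count: 16. Longest linear sequence: 15 steps (steps 1–9 and 11–16).

Steps most likely to fail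

Step 3. The enantiotopic protons may be discriminated less well when the enolate is formed first and alkylated afterwards. Proton exchange between enolate and product during the slow alkylation may erode the exo-methyl configuration or lead to double methylation. Warming may also trigger β-elimination of the oxygen bridge. The fallback sets out from 5 and comes back at 7, and it separates the asymmetric event from the C–C bond formation. Ketone 5 is deprotonated by the chiral lithium amide with Me3SiCl already present (internal quench). This gives (1S,5R)-3-(trimethylsilyloxy)-8-oxabicyclo[3.2.1]oct-2-ene F1, which is isolated and purified. MeLi in THF then cleaves the O–Si bond and releases the amine-free lithium enolate 6 regiospecifically, and MeI converts it into 7.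

Step 7. Facial selectivity may be poor, because the polar effect of the C2′–O bond, which favours attack anti to oxygen, can compete with the steric shielding by the ethano bridge. The fallback sets out from 10 and comes back at 11, and it corrects C1′ by substitution instead of relying on the hydride trajectory. Dione 10 is reduced without regard to selectivity (NaBH4, MeOH, −78 °C). The unwanted epimer, (1S,2S,5R,6R)-5-hydroxy-2-methyl-3,9-dioxabicyclo[4.2.1]nonan-4-one F2, is subjected to Mitsunobu inversion with chloroacetic acid (PPh3, DIAD, toluene). This gives (1S,2S,5S,6R)-2-methyl-4-oxo-3,9-dioxabicyclo[4.2.1]nonan-5-yl chloroacetate F3. Its chloroacetyl group is removed with thiourea and NaHCO3 in EtOH, which leaves the lactone intact and gives 11.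

Step 12. Chemoselectivity may be lost through competing hydrozirconation of the cinnamate alkene, attack on the ester, or over-reduction of the aldehyde. The fallback sets out from 12 and comes back at 18, and it replaces the amide and hydride manifold by a thioester and a palladium-catalysed silane reduction. Lactone 12 is opened with EtSH and AlMe3 to S-ethyl (2S)-2-[(tert-butyldimethylsilyl)oxy]-2-{(2R,5S)-5-[(1S)-1-hydroxyethyl]oxolan-2-yl}ethanethioate F4. Steglich esterification with 16 gives the coumarate thioester F5. Fukuyama reduction (Et3SiH, Pd/C, acetone, rt) then converts the thioester alone into aldehyde 18.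

Further compounds
F1 | step 3 | (1S,5R)-3-(trimethylsilyloxy)-8-oxabicyclo[3.2.1]oct-2-ene | C[Si](C)(C)OC1=C[C@@H]2CC[C@H](C1)O2
F2 | step 7 | (1S,2S,5R,6R)-5-hydroxy-2-methyl-3,9-dioxabicyclo[4.2.1]nonan-4-one | C[C@H]1[C@@H]2CC[C@H]([C@@H](O)C(=O)O1)O2
F3 | step 7 | (1S,2S,5S,6R)-2-methyl-4-oxo-3,9-dioxabicyclo[4.2.1]nonan-5-yl chloroacetate | C[C@H]1[C@@H]2CC[C@H]([C@H](OC(=O)CCl)C(=O)O1)O2
F4 | step 12 | S-ethyl (2S)-2-[(tert-butyldimethylsilyl)oxy]-2-{(2R,5S)-5-[(1S)-1-hydroxyethyl]oxolan-2-yl}ethanethioate | C[C@H](O)[C@@H]1CC[C@H]([C@H](O[Si](C)(C)C(C)(C)C)C(=O)SCC)O1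
F5 | step 12 | (1S)-1-{(2S,5R)-5-[(1S)-1-[(tert-butyldimethylsilyl)oxy]-2-(ethylsulfanyl)-2-oxoethyl]oxolan-2-yl}ethyl (E)-3-{4-[(tert-butyldimethylsilyl)oxy]phenyl}prop-2-enoate | C[C@H](OC(=O)/C=C/c1ccc(O[Si](C)(C)C(C)(C)C)cc1)[C@@H]1CC[C@H]([C@H](O[Si](C)(C)C(C)(C)C)C(=O)SCC)O1
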